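**Plan**

- Retrosynthetic cuts: first the three benzyl ethers and the ketone (from a benzylic carbinol). Next the CH2–O bond of the tetrahydrofuran ring that carries the ketone-bearing arene (lactone reduction and re-closure). Then, in one [3+2] event, the two C–C bonds CH2–CH(ring fusion) and CH(ring fusion)–CH(aryl) of the other tetrahydrofuran ring. This leaves a γ-aryl butenolide and an aryl acetal.
- Enabling feature: in the tetrahydrofuran ring that bears the dihydrobenzofuranyl group, the sequence CH2–O–CH(Ar) is a masked carbonyl ylide. The two ring-fusion CH carbons are the C=C of a butenolide. Its lactone carbonyl (later reduced to the CH2 of the second ring) activates the alkene, and its γ-aryl stereocentre directs the addition.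
- Forward order: the dihydrobenzofuran ring is made by C–H insertion and carried as an acetal. The side chain is made by an auxiliary aldol, then the butenolide ring is built. The [3+2] cycloaddition closes the first tetrahydrofuran ring cis-fused on the lactone. The lactone is reduced and re-closed as the second tetrahydrofuran ring. Deprotection, benzylic oxidation and debenzylation finish the route.
- Stereochemistry: the cis C2/C3 pair of the dihydrobenzofuran comes from a chiral dirhodium catalyst. The ketone α-carbon comes from an oxazolidinone auxiliary. The butenolide γ-carbon comes from a zinc–ProPhenol alkynylation and is relayed by the cycloaddition (anti face, exo aryl) to the other three furofuran centres.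

Key step: step 17

Assumption: the senses of induction of Rh2(R-PTTL)4 and of the (S,S)-ProPhenol–zinc catalyst are taken to be those needed here (the antipodal ligand is used if either proves opposite), and the carbinol configuration drawn for the side chain is that of the syn aldol and is of no consequence because this carbon ends as the ketone.

**Route**

Step 1
Reactants: 1 5-iodovanillin; 2 4-(benzyloxy)-3-methoxybenzyl alcohol
Product: 3 4-{[4-(benzyloxy)-3-methoxybenzyl]oxy}-3-iodo-5-methoxybenzaldehyde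
Conditions: PPh3, DIAD, THF, 0 °C → rt
Reagents that add atoms: none
Why: Mitsunobu etherification, in which the acidic hindered phenol is alkylated by the activated electron-rich benzylic alcohol under neutral conditions that leave the aldehyde untouched.

Step 2
Reactants: 3 iodo aldehyde; 4 (trimethylsilyl)methanol
Product: 5 bis[(trimethylsilyl)methyl] acetal of 3
Conditions: 4 (2.5 equiv), PPTS (cat.), benzene, reflux, Dean–Stark trap
Reagents that add atoms: none
Why: Acid-catalysed acetalisation with azeotropic removal of water, giving an acetal that masks the aldehyde through the next four steps and later serves as the source of the silylmethyl oxocarbenium ion of step 17.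

Step 3
Reactants: 5 aryl iodide acetal; 6 ethyl diazoacetate
Product: 7 ethyl aryldiazoacetate
Conditions: 6 (1.5 equiv), Pd(PPh3)4 (5 mol %), Ag2CO3 (0.5 equiv), Et3N, toluene, rt
Reagents that add atoms: none
Why: Palladium-catalysed cross-coupling of an aryl iodide with the C–H bond of ethyl diazoacetate (oxidative addition, silver- and base-assisted transfer of the diazo ester to palladium, reductive elimination with the diazo group retained) gives the aryldiazoacetate directly.

Step 4
Reactants: 7 ethyl aryldiazoacetate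
Product: 8 ethyl (2S,3R)-cis-2-aryl-2,3-dihydrobenzofuran-3-carboxylate
Conditions: Rh2(R-PTTL)4 (dirhodium tetrakis[N-phthaloyl-(R)-tert-leucinate], 1 mol %), toluene, −60 °C
Reagents that add atoms: none
Why: Intramolecular 1,5 C–H insertion of the rhodium-bound aryl(ester)carbene into the ether-activated benzylic C–H bond closes the dihydrofuran ring, the insertion being kinetically cis-selective and the chiral carboxylate ligand sphere setting both new stereocentres (2S,3R).

Step 5
Reactants: 8 cis ester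
Product: 9 (2S,3S)-cis-3-(hydroxymethyl)dihydrobenzofuran acetal
Conditions: LiAlH4, THF, −40 → 0 °C; aqueous potassium sodium tartrate work-up
Reagents that add atoms: none
Why: Hydride reduction of the ester at low temperature should be faster than enolisation, so the cis relationship is kept, and C3 cannot epimerise once it carries CH2OH.

Step 6
Reactants: 9 primary alcohol
Product: 10 tert-butyldimethylsilyl ether of 9
Conditions: TBSCl, imidazole, DMF, rt
Reagents that add atoms: tert-butyldimethylsilyl chloride CC(C)(C)[Si](C)(C)Cl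
Why: Standard silylation of the primary alcohol, which would otherwise capture the oxocarbenium ion in step 17.

Step 7
Reactants: 11 2-allyl-6-methoxyphenol
Product: 12 2-allyl-4-bromo-6-methoxyphenol
Conditions: NBS, MeCN, 0 °C
Reagents that add atoms: N-bromosuccinimide O=C1CCC(=O)N1Br
Why: Electrophilic aromatic bromination directed para by the free phenol (both ortho positions are blocked), which should be faster than addition to the isolated allyl double bond at 0 °C.

Step 8
Reactants: 12 bromophenol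
Product: 13 1-allyl-2-(benzyloxy)-5-bromo-3-methoxybenzene
Conditions: BnBr, K2CO3, DMF, rt
Reagents that add atoms: benzyl bromide BrCc1ccccc1
Why: Williamson etherification of the phenoxide.

Step 9
Reactants: 13 allyl arene
Product: 15 2-[2-(benzyloxy)-5-bromo-3-methoxyphenyl]acetic acid, via arylacetaldehyde 14 (not isolated)
Conditions: O3, acetone/H2O (95:5), 0 °C; then NaClO2, NaH2PO4, 2-methyl-2-butene, t-BuOH/H2O, rt
Reagents that add atoms: ozone [O-][O+]=O; sodium chlorite [Na+].[O-]Cl=O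
Why: Ozonolysis in wet acetone gives the arylacetaldehyde directly, and Pinnick oxidation of the crude aldehyde avoids handling this enolisable intermediate.

Step 10
Reactants: 15 arylacetic acid; 16 (R)-4-benzyl-1,3-oxazolidin-2-one
Product: 18 N-(arylacetyl)oxazolidinone, via mixed pivalic anhydride 17 (not isolated)
Conditions: PivCl, Et3N, THF, −20 °C; then 16, LiCl, −20 °C → rt
Reagents that add atoms: none
Why: N-Acylation of the oxazolidinone by the mixed pivalic anhydride under LiCl/Et3N activation, a standard entry to N-acyl oxazolidinones.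

Step 11
Reactants: 18 N-(arylacetyl)oxazolidinone; 19 4-(benzyloxy)-3-methoxybenzaldehyde
Product: 21 (2R,3R) syn-aldol adduct, via Z-boron enolate 20 (not isolated)
Conditions: Bu2BOTf, i-Pr2NEt, CH2Cl2, −78 → 0 °C; 19, −78 → 0 °C; then pH 7 buffer, MeOH, 30% H2O2, 0 °C
Reagents that add atoms: none
Why: Evans syn-aldol reaction, in which the Z-boron enolate reacts through a closed chair transition state on the face away from the benzyl group of the auxiliary and so sets the aryl-bearing carbon (2R, the later ketone α-carbon) and the carbinol carbon (3R).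

Step 12
Reactants: 21 aldol adduct
Product: 22 (1R,2S)-1,2-diarylpropane-1,3-diol
Conditions: LiBH4, H2O (1 equiv), Et2O/THF, 0 °C
Reagents that add atoms: none
Why: Reductive removal of the auxiliary with LiBH4 attacks the exocyclic imide carbonyl selectively and leaves the aryl bromide and both stereocentres untouched.

Step 13
Reactants: 22 1,3-diol
Product: 23 (4R,5S)-4,5-diaryl-2,2-dimethyl-1,3-dioxane
Conditions: 2,2-dimethoxypropane, PPTS (cat.), CH2Cl2, rt
Reagents that add atoms: 2,2-dimethoxypropane COC(C)(C)OC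
Why: Acetonide formation from the 1,3-diol protects both hydroxyl groups in one step and ties down the benzylic oxygen.

Step 14
Reactants: 23 aryl bromide
Product: 25 aryl aldehyde, via aryllithium 24 (not isolated)
Conditions: n-BuLi, THF, −78 °C; then DMF, −78 → 0 °C; aqueous NH4Cl
Reagents that add atoms: N,N-dimethylformamide CN(C)C=O
Why: Bromine–lithium exchange at −78 °C followed by formylation with DMF, conditions to which acetonide and benzyl ethers are inert.

Step 15
Reactants: 25 aryl aldehyde; 26 methyl propiolate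
Product: 27 methyl (4R)-4-aryl-4-hydroxybut-2-ynoate
Conditions: 26 (3 equiv), Me2Zn (3 equiv), (S,S)-ProPhenol (20 mol %), Ph3PO (40 mol %), toluene, 4 °C
Reagents that add atoms: none
Why: Zinc–ProPhenol-catalysed enantioselective addition of the zinc acetylide of methyl propiolate to the aldehyde, the dinuclear zinc catalyst setting the carbinol stereocentre (R) that becomes the γ-carbon of the butenolide.

Step 16
Reactants: 27 propargylic alcohol
Product: 29 (5S)-5-aryl-furan-2(5H)-one, via Z-hydroxy enoate 28 (not isolated)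
Conditions: H2 (1 atm), Pd/CaCO3 poisoned with Pb(OAc)2 (Lindlar catalyst), quinoline, EtOAc, rt; then PPTS (cat.), CH2Cl2, rt
Reagents that add atoms: none
Why: Lindlar semihydrogenation gives the Z-γ-hydroxy enoate, which lactonises to the butenolide without touching the stereocentre or the benzyl ethers.

Step 17
Reactants: 10 bis(silylmethyl) acetal; 29 butenolide
Product: 32 cis-fused furofuranone cycloadduct (3S,3aR,6S,6aS), via oxocarbenium triflate 30 (not isolated), via carbonyl ylide 31 (not isolated)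
Conditions: 10 (2 equiv), TMSOTf (1.9 equiv), 2,6-di-tert-butyl-4-methylpyridine (0.2 equiv), CH2Cl2, −78 °C, 15 min; then 29 (1 equiv) and Bu4N[Ph3SiF2] (2.2 equiv), −78 → −30 °C
Reagents that add atoms: none
Why: Proposed new method: TMSOTf ionises acetal 10 to the aryl-stabilised (silylmethyl)oxocarbenium triflate 30, fluoride then removes the silyl group in a 1,3-elimination to give the non-stabilised carbonyl ylide 31, and this nucleophilic 1,3-dipole adds across the electron-poor C=C of butenolide 29, forming the CH2–C(β) and ArCH–C(α) bonds in one event. The closest known reaction type is the fluoride-induced 1,3-elimination of α-halo (silylmethyl) ethers to carbonyl ylides and their [3+2] cycloaddition to α,β-unsaturated esters; new here are the ionisation of a bis(silylmethyl) acetal as ylide source, the electron-rich aryl substituent and the γ-aryl butenolide as dipolarophile. The tetrahydrofuran ring closes by an intermolecular suprafacial [3+2] cycloaddition (four π electrons of the dipole, two of the alkene) in which both C–C bonds form on one face of the lactone, so the new ring is necessarily cis-fused. The two ring-fusion stereocentres are controlled by the γ-stereocentre of 29, whose aryl group blocks one face so that the dipole adds anti to it, and the ArCH stereocentre by an exo approach of the E-configured ylide that keeps its aryl group away from the lactone ring. The regiochemistry needed (CH2 terminus to the β-carbon) follows from the polarisation of the ylide, whose benzylic terminus is stabilised as a cation by the para ring oxygen while the CH2 terminus carries the negative charge, which matches the β-electrophilic and α-nucleophilic character of the enoate. Ionisation before the butenolide is added, a slight deficit of TMSOTf and a weakly basic fluoride source should keep the acid- and base-sensitive γ-aryl butenolide, the acetonide and the cis-dihydrobenzofuran intact.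

Step 18
Reactants: 32 furofuranone
Product: 33 1,4-diol (benzylic secondary and primary hydroxyl)
Conditions: LiAlH4, THF, 0 °C; aqueous potassium sodium tartrate work-up
Reagents that add atoms: none
Why: LiAlH4 reduction of the lactone to the 1,4-diol, with no epimerisable centre present and with silyl ether, acetonide and benzyl ethers inert.

Step 19
Reactants: 33 1,4-diol
Product: 35 protected (1S,3aR,4S,6aR)-furofuran, via primary mesylate 34 (not isolated)
Conditions: MsCl (1.1 equiv), Et3N, CH2Cl2, −20 °C → rt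
Reagents that add atoms: none
Why: Selective mesylation of the primary hydroxyl and intramolecular 5-exo-tet SN2 displacement by the benzylic hydroxyl close the second tetrahydrofuran ring with retention at the benzylic carbon, the classical cyclodehydration of furofuran lignan synthesis.

Step 20
Reactants: 35 protected furofuran
Product: 36 triol (benzylic carbinol and two primary alcohols)
Conditions: AcOH/THF/H2O (3:1:1), 40 °C
Reagents that add atoms: none
Why: Aqueous acetic acid hydrolyses the acetonide and the primary silyl ether in one operation, and in water any SN1 exchange at the benzylic carbinol only returns the alcohol.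

Step 21
Reactants: 36 triol
Product: 37 tri-O-benzyl β-hydroxy ketone
Conditions: activated MnO2 (excess), CH2Cl2, rt
Reagents that add atoms: none
Why: Activated MnO2 oxidises benzylic alcohols but not saturated primary alcohols, so only the benzylic carbinol becomes the ketone, and under these neutral conditions the α-aryl stereocentre should not enolise.

Step 22
Reactants: 37 tri-O-benzyl ketone
Product: 38 CNP0174045.1
Conditions: H2 (1 atm), 10% Pd/C, EtOAc/MeOH, rt, stopped at complete debenzylation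
Reagents that add atoms: none
Why: Hydrogenolysis of the three aryl benzyl ethers over Pd/C under neutral conditions should be much faster than cleavage of the dialkyl benzylic ethers or reduction of the aryl ketone, and it avoids acid or base that would epimerise the ketone α-carbon or the cis-dihydrobenzofuran.

**Compound list**

Shorthand used in names: DHB = (2S,3S)-2-[4-(benzyloxy)-3-methoxyphenyl]-3-{[(tert-butyldimethylsilyl)oxy]methyl}-7-methoxy-2,3-dihydro-1-benzofuran-5-yl (2,3-cis); DOX = (4R,5S)-4-[4-(benzyloxy)-3-methoxyphenyl]-2,2-dimethyl-1,3-dioxan-5-yl.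

1 | 5-iodovanillin (4-hydroxy-3-iodo-5-methoxybenzaldehyde) | O=Cc1cc(I)c(O)c(OC)c1 | starting material
2 | 4-(benzyloxy)-3-methoxybenzyl alcohol | OCc1ccc(OCc2ccccc2)c(OC)c1 | starting material
3 | 4-{[4-(benzyloxy)-3-methoxybenzyl]oxy}-3-iodo-5-methoxybenzaldehyde | O=Cc1cc(I)c(OCc2ccc(OCc3ccccc3)c(OC)c2)c(OC)c1 | intermediate
4 | (trimethylsilyl)methanol | C[Si](C)(C)CO | starting material
5 | 2-{[4-(benzyloxy)-3-methoxybenzyl]oxy}-5-{bis[(trimethylsilyl)methoxy]methyl}-1-iodo-3-methoxybenzene | C[Si](C)(C)COC(OC[Si](C)(C)C)c1cc(I)c(OCc2ccc(OCc3ccccc3)c(OC)c2)c(OC)c1 | intermediate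
6 | ethyl diazoacetate | CCOC(=O)C=[N+]=[N-] | starting material
7 | ethyl 2-(2-{[4-(benzyloxy)-3-methoxybenzyl]oxy}-5-{bis[(trimethylsilyl)methoxy]methyl}-3-methoxyphenyl)-2-diazoacetate | CCOC(=O)C(=[N+]=[N-])c1cc(C(OC[Si](C)(C)C)OC[Si](C)(C)C)cc(OC)c1OCc1ccc(OCc2ccccc2)c(OC)c1 | intermediate
8 | ethyl (2S,3R)-2-[4-(benzyloxy)-3-methoxyphenyl]-5-{bis[(trimethylsilyl)methoxy]methyl}-7-methoxy-2,3-dihydro-1-benzofuran-3-carboxylate (2,3-cis) | C[Si](C)(C)COC(OC[Si](C)(C)C)c1cc(OC)c2c(c1)[C@@H](C(=O)OCC)[C@@H](c1ccc(OCc3ccccc3)c(OC)c1)O2 | intermediate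
9 | {(2S,3S)-2-[4-(benzyloxy)-3-methoxyphenyl]-5-{bis[(trimethylsilyl)methoxy]methyl}-7-methoxy-2,3-dihydro-1-benzofuran-3-yl}methanol (2,3-cis) | C[Si](C)(C)COC(OC[Si](C)(C)C)c1cc(OC)c2c(c1)[C@@H](CO)[C@@H](c1ccc(OCc3ccccc3)c(OC)c1)O2 | intermediate
10 | DHB–CH[OCH2Si(CH3)3]2, the tert-butyldimethylsilyl ether of 9 | C[Si](C)(C)COC(OC[Si](C)(C)C)c1cc(OC)c2c(c1)[C@@H](CO[Si](C)(C)C(C)(C)C)[C@@H](c1ccc(OCc3ccccc3)c(OC)c1)O2 | intermediate
11 | 2-allyl-6-methoxyphenol | C=CCc1cccc(OC)c1O | starting material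
12 | 2-allyl-4-bromo-6-methoxyphenol | C=CCc1cc(Br)cc(OC)c1O | intermediate
13 | 1-allyl-2-(benzyloxy)-5-bromo-3-methoxybenzene | C=CCc1cc(Br)cc(OC)c1OCc1ccccc1 | intermediate
14 | 2-[2-(benzyloxy)-5-bromo-3-methoxyphenyl]acetaldehyde | O=CCc1cc(Br)cc(OC)c1OCc1ccccc1 | intermediate
15 | 2-[2-(benzyloxy)-5-bromo-3-methoxyphenyl]acetic acid | OC(=O)Cc1cc(Br)cc(OC)c1OCc1ccccc1 | intermediate
16 | (R)-4-benzyl-1,3-oxazolidin-2-one | O=C1N[C@H](Cc2ccccc2)CO1 | starting material
17 | 2-[2-(benzyloxy)-5-bromo-3-methoxyphenyl]acetic pivalic anhydride | CC(C)(C)C(=O)OC(=O)Cc1cc(Br)cc(OC)c1OCc1ccccc1 | intermediate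
18 | (R)-4-benzyl-3-{2-[2-(benzyloxy)-5-bromo-3-methoxyphenyl]acetyl}-1,3-oxazolidin-2-one | O=C(Cc1cc(Br)cc(OC)c1OCc1ccccc1)N1[C@H](Cc2ccccc2)COC1=O | intermediate
19 | 4-(benzyloxy)-3-methoxybenzaldehyde | O=Cc1ccc(OCc2ccccc2)c(OC)c1 | starting material
20 | (Z)-dibutylboron enolate of 18 | CCCCB(CCCC)O/C(=C\c1cc(Br)cc(OC)c1OCc1ccccc1)N1[C@H](Cc2ccccc2)COC1=O | intermediate
21 | (R)-4-benzyl-3-{(2R,3R)-3-[4-(benzyloxy)-3-methoxyphenyl]-2-[2-(benzyloxy)-5-bromo-3-methoxyphenyl]-3-hydroxypropanoyl}-1,3-oxazolidin-2-one | COc1cc([C@H](O)[C@H](C(=O)N2[C@H](Cc3ccccc3)COC2=O)c2cc(Br)cc(OC)c2OCc2ccccc2)ccc1OCc1ccccc1 | intermediate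
22 | (1R,2S)-1-[4-(benzyloxy)-3-methoxyphenyl]-2-[2-(benzyloxy)-5-bromo-3-methoxyphenyl]propane-1,3-diol | COc1cc([C@H](O)[C@H](CO)c2cc(Br)cc(OC)c2OCc2ccccc2)ccc1OCc1ccccc1 | intermediate
23 | (4R,5S)-4-[4-(benzyloxy)-3-methoxyphenyl]-5-[2-(benzyloxy)-5-bromo-3-methoxyphenyl]-2,2-dimethyl-1,3-dioxane | COc1cc([C@@H]2OC(C)(C)OC[C@@H]2c2cc(Br)cc(OC)c2OCc2ccccc2)ccc1OCc1ccccc1 | intermediate
24 | aryllithium from 23 (Li in place of Br) | COc1cc([C@@H]2OC(C)(C)OC[C@@H]2c2cc([Li])cc(OC)c2OCc2ccccc2)ccc1OCc1ccccc1 | intermediate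
25 | 4-(benzyloxy)-3-methoxy-5-(DOX)benzaldehyde | COc1cc([C@@H]2OC(C)(C)OC[C@@H]2c2cc(C=O)cc(OC)c2OCc2ccccc2)ccc1OCc1ccccc1 | intermediate
26 | methyl propiolate | C#CC(=O)OC | starting material
27 | methyl (4R)-4-[4-(benzyloxy)-3-methoxy-5-(DOX)phenyl]-4-hydroxybut-2-ynoate | COc1cc([C@@H]2OC(C)(C)OC[C@@H]2c2cc([C@@H](O)C#CC(=O)OC)cc(OC)c2OCc2ccccc2)ccc1OCc1ccccc1 | intermediate
28 | methyl (2Z,4S)-4-[4-(benzyloxy)-3-methoxy-5-(DOX)phenyl]-4-hydroxybut-2-enoate | COc1cc([C@@H]2OC(C)(C)OC[C@@H]2c2cc([C@@H](O)/C=C\C(=O)OC)cc(OC)c2OCc2ccccc2)ccc1OCc1ccccc1 | intermediate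
29 | (5S)-5-[4-(benzyloxy)-3-methoxy-5-(DOX)phenyl]furan-2(5H)-one | COc1cc([C@@H]2OC(C)(C)OC[C@@H]2c2cc([C@H]3OC(=O)C=C3)cc(OC)c2OCc2ccccc2)ccc1OCc1ccccc1 | intermediate
30 | (E)-DHB–CH=O(+)–CH2Si(CH3)3 triflate, the O-[(trimethylsilyl)methyl] oxocarbenium salt | C[Si](C)(C)C/[O+]=C/c1cc(OC)c2c(c1)[C@@H](CO[Si](C)(C)C(C)(C)C)[C@@H](c1ccc(OCc3ccccc3)c(OC)c1)O2.[O-]S(=O)(=O)C(F)(F)F | intermediate
31 | (E)-DHB–CH=O(+)–CH2(−), the carbonyl ylide | [CH2-]/[O+]=C/c1cc(OC)c2c(c1)[C@@H](CO[Si](C)(C)C(C)(C)C)[C@@H](c1ccc(OCc3ccccc3)c(OC)c1)O2 | intermediate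
32 | (3S,3aR,6S,6aS)-3-[4-(benzyloxy)-3-methoxy-5-(DOX)phenyl]-6-(DHB)-tetrahydro-1H,3H-furo[3,4-c]furan-1-one | COc1cc([C@@H]2OC(C)(C)OC[C@@H]2c2cc([C@H]3OC(=O)[C@H]4[C@@H]3CO[C@@H]4c3cc(OC)c4c(c3)[C@@H](CO[Si](C)(C)C(C)(C)C)[C@@H](c3ccc(OCc5ccccc5)c(OC)c3)O4)cc(OC)c2OCc2ccccc2)ccc1OCc1ccccc1 | intermediate
33 | (S)-[4-(benzyloxy)-3-methoxy-5-(DOX)phenyl][(3R,4R,5S)-5-(DHB)-4-(hydroxymethyl)oxolan-3-yl]methanol | COc1cc([C@@H]2OC(C)(C)OC[C@@H]2c2cc([C@@H](O)[C@H]3CO[C@H](c4cc(OC)c5c(c4)[C@@H](CO[Si](C)(C)C(C)(C)C)[C@@H](c4ccc(OCc6ccccc6)c(OC)c4)O5)[C@H]3CO)cc(OC)c2OCc2ccccc2)ccc1OCc1ccccc1 | intermediate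
34 | primary methanesulfonate of 33 (CH2OSO2CH3 on the oxolane, benzylic OH free) | COc1cc([C@@H]2OC(C)(C)OC[C@@H]2c2cc([C@@H](O)[C@H]3CO[C@H](c4cc(OC)c5c(c4)[C@@H](CO[Si](C)(C)C(C)(C)C)[C@@H](c4ccc(OCc6ccccc6)c(OC)c4)O5)[C@H]3COS(C)(=O)=O)cc(OC)c2OCc2ccccc2)ccc1OCc1ccccc1 | intermediate
35 | (1S,3aR,4S,6aR)-1-[4-(benzyloxy)-3-methoxy-5-(DOX)phenyl]-4-(DHB)-tetrahydro-1H,3H-furo[3,4-c]furan | COc1cc([C@@H]2OC(C)(C)OC[C@@H]2c2cc([C@H]3OC[C@H]4[C@@H]3CO[C@@H]4c3cc(OC)c4c(c3)[C@@H](CO[Si](C)(C)C(C)(C)C)[C@@H](c3ccc(OCc5ccccc5)c(OC)c3)O4)cc(OC)c2OCc2ccccc2)ccc1OCc1ccccc1 | intermediate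
36 | (1R,2S)-1-[4-(benzyloxy)-3-methoxyphenyl]-2-{2-(benzyloxy)-5-[(1S,3aR,4S,6aR)-4-{(2S,3S)-2-[4-(benzyloxy)-3-methoxyphenyl]-3-(hydroxymethyl)-7-methoxy-2,3-dihydro-1-benzofuran-5-yl}tetrahydro-1H,3H-furo[3,4-c]furan-1-yl]-3-methoxyphenyl}propane-1,3-diol | COc1cc([C@H](O)[C@H](CO)c2cc([C@H]3OC[C@H]4[C@@H]3CO[C@@H]4c3cc(OC)c4c(c3)[C@@H](CO)[C@@H](c3ccc(OCc5ccccc5)c(OC)c3)O4)cc(OC)c2OCc2ccccc2)ccc1OCc1ccccc1 | intermediate
37 | (2S)-1-[4-(benzyloxy)-3-methoxyphenyl]-2-{2-(benzyloxy)-5-[(1S,3aR,4S,6aR)-4-{(2S,3S)-2-[4-(benzyloxy)-3-methoxyphenyl]-3-(hydroxymethyl)-7-methoxy-2,3-dihydro-1-benzofuran-5-yl}tetrahydro-1H,3H-furo[3,4-c]furan-1-yl]-3-methoxyphenyl}-3-hydroxypropan-1-one | COc1cc(C(=O)[C@H](CO)c2cc([C@H]3OC[C@H]4[C@@H]3CO[C@@H]4c3cc(OC)c4c(c3)[C@@H](CO)[C@@H](c3ccc(OCc5ccccc5)c(OC)c3)O4)cc(OC)c2OCc2ccccc2)ccc1OCc1ccccc1 | intermediate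
38 | CNP0174045.1, (2S)-3-hydroxy-1-(4-hydroxy-3-methoxyphenyl)-2-{2-hydroxy-5-[(1S,3aR,4S,6aR)-4-{(2S,3S)-2-(4-hydroxy-3-methoxyphenyl)-3-(hydroxymethyl)-7-methoxy-2,3-dihydro-1-benzofuran-5-yl}tetrahydro-1H,3H-furo[3,4-c]furan-1-yl]-3-methoxyphenyl}propan-1-one | COc1cc(C(=O)[C@H](CO)c2cc([C@H]3OC[C@H]4[C@@H]3CO[C@@H]4c3cc(OC)c4c(c3)[C@@H](CO)[C@@H](c3ccc(O)c(OC)c3)O4)cc(OC)c2O)ccc1O | target

**Step count and risks**

Total step count: 22. Longest linear sequence: 16 steps (steps 7–16, then 17–22, from 2-allyl-6-methoxyphenol); the other branch is steps 1–6.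

Steps most likely to fail:

1. Step 17. The ylide may collapse (ring closure to the oxirane, protonation or self-reaction) before the butenolide traps it. Exo or facial control may erode. The fluoride source may racemise the γ-aryl butenolide through its furanolate. Fallback, from 10 and 29, returning at 32, by the known three-component carbonyl ylide cycloaddition:
   - Acetal 10 is hydrolysed (PPTS, acetone/H2O, rt) to the aldehyde F1.
   - Ethyl diazoacetate 6 is added slowly to F1 and butenolide 29 with Rh2(OAc)4 (cat., CH2Cl2, rt). The rhodium-bound carbene and the aldehyde oxygen form an ester-stabilised carbonyl ylide, which should add to 29 in the same regiochemical and facial sense to give the ethoxycarbonyl-substituted cycloadduct F2. The configuration at the ester-bearing carbon is of no consequence.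
   - LiOH, THF/H2O, 0 °C, then acidification to pH 4 (the lactone re-closes) gives the carboxylic acid F3.
   - Barton decarboxylation replaces CO2H by H and gives 32: 2-mercaptopyridine N-oxide, EDC, DMAP, CH2Cl2 in the dark give the thiohydroxamate ester F4, not isolated, which is then treated with t-BuSH under visible light.

2. Step 22. Hydrogenation of the aryl ketone and hydrogenolysis at the carbon next to it may compete with debenzylation. Fallback, from 35, returning at 38, by exchanging benzyl for silyl protection before the ketone exists: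
   - H2, Pd/C, EtOAc on 35 gives the triphenol F5.
   - TBSOTf, 2,6-lutidine, CH2Cl2 gives the tris(aryl silyl ether) F6.
   - AcOH/THF/H2O, 40 °C removes the acetonide and the alkyl silyl ether while the aryl silyl ethers stay, giving the triol F7.
   - Activated MnO2, CH2Cl2 gives the ketone F8.
   - Et3N·3HF, THF, rt removes the three aryl silyl groups under weakly acidic, non-reducing conditions and gives 38.

3. Step 21. The oxidation on the MnO2 surface may be slow at the hindered carbinol, may touch the primary alcohols, or may trigger retro-aldol loss of formaldehyde. Fallback, from 36, returning at 37, by protection, oxidation and deprotection: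
   - TBSCl (2.2 equiv), imidazole, DMF, 0 °C silylates the two primary hydroxyls and gives the bis(silyl ether) F9.
   - Dess–Martin periodinane, NaHCO3, CH2Cl2 oxidises the remaining benzylic alcohol and gives the ketone F10.
   - HF·pyridine, THF/pyridine, 0 °C gives 37.

Further compounds
F1 | step 17 | (2S,3S)-2-[4-(benzyloxy)-3-methoxyphenyl]-3-{[(tert-butyldimethylsilyl)oxy]methyl}-7-methoxy-2,3-dihydro-1-benzofuran-5-carbaldehyde | O=Cc1cc(OC)c2c(c1)[C@@H](CO[Si](C)(C)C(C)(C)C)[C@@H](c1ccc(OCc3ccccc3)c(OC)c1)O2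
F2 | step 17 | 32 bearing an ethoxycarbonyl group on the CH2 carbon of the new tetrahydrofuran ring (both epimers at that carbon) | COc1cc([C@@H]2OC(C)(C)OC[C@@H]2c2cc([C@H]3OC(=O)[C@H]4[C@@H]3C(C(=O)OCC)O[C@@H]4c3cc(OC)c4c(c3)[C@@H](CO[Si](C)(C)C(C)(C)C)[C@@H](c3ccc(OCc5ccccc5)c(OC)c3)O4)cc(OC)c2OCc2ccccc2)ccc1OCc1ccccc1
F3 | step 17 | carboxylic acid from F2 | COc1cc([C@@H]2OC(C)(C)OC[C@@H]2c2cc([C@H]3OC(=O)[C@H]4[C@@H]3C(C(=O)O)O[C@@H]4c3cc(OC)c4c(c3)[C@@H](CO[Si](C)(C)C(C)(C)C)[C@@H](c3ccc(OCc5ccccc5)c(OC)c3)O4)cc(OC)c2OCc2ccccc2)ccc1OCc1ccccc1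
F4 | step 17 | 2-thioxopyridin-1(2H)-yl ester of F3 (not isolated) | COc1cc([C@@H]2OC(C)(C)OC[C@@H]2c2cc([C@H]3OC(=O)[C@H]4[C@@H]3C(C(=O)ON3C=CC=CC3=S)O[C@@H]4c3cc(OC)c4c(c3)[C@@H](CO[Si](C)(C)C(C)(C)C)[C@@H](c3ccc(OCc5ccccc5)c(OC)c3)O4)cc(OC)c2OCc2ccccc2)ccc1OCc1ccccc1
F5 | step 22 | triphenol from 35 (three benzyl groups removed, acetonide and alkyl silyl ether kept) | COc1cc([C@@H]2OC(C)(C)OC[C@@H]2c2cc([C@H]3OC[C@H]4[C@@H]3CO[C@@H]4c3cc(OC)c4c(c3)[C@@H](CO[Si](C)(C)C(C)(C)C)[C@@H](c3ccc(O)c(OC)c3)O4)cc(OC)c2O)ccc1O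
F6 | step 22 | tris(aryl tert-butyldimethylsilyl ether) of F5 | COc1cc([C@@H]2OC(C)(C)OC[C@@H]2c2cc([C@H]3OC[C@H]4[C@@H]3CO[C@@H]4c3cc(OC)c4c(c3)[C@@H](CO[Si](C)(C)C(C)(C)C)[C@@H](c3ccc(O[Si](C)(C)C(C)(C)C)c(OC)c3)O4)cc(OC)c2O[Si](C)(C)C(C)(C)C)ccc1O[Si](C)(C)C(C)(C)C
F7 | step 22 | triol with three aryl silyl ethers (silyl analogue of 36) | COc1cc([C@H](O)[C@H](CO)c2cc([C@H]3OC[C@H]4[C@@H]3CO[C@@H]4c3cc(OC)c4c(c3)[C@@H](CO)[C@@H](c3ccc(O[Si](C)(C)C(C)(C)C)c(OC)c3)O4)cc(OC)c2O[Si](C)(C)C(C)(C)C)ccc1O[Si](C)(C)C(C)(C)C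
F8 | step 22 | β-hydroxy ketone with three aryl silyl ethers (silyl analogue of 37) | COc1cc(C(=O)[C@H](CO)c2cc([C@H]3OC[C@H]4[C@@H]3CO[C@@H]4c3cc(OC)c4c(c3)[C@@H](CO)[C@@H](c3ccc(O[Si](C)(C)C(C)(C)C)c(OC)c3)O4)cc(OC)c2O[Si](C)(C)C(C)(C)C)ccc1O[Si](C)(C)C(C)(C)C
F9 | step 21 | bis(primary tert-butyldimethylsilyl ether) of 36, benzylic OH free | COc1cc([C@H](O)[C@H](CO[Si](C)(C)C(C)(C)C)c2cc([C@H]3OC[C@H]4[C@@H]3CO[C@@H]4c3cc(OC)c4c(c3)[C@@H](CO[Si](C)(C)C(C)(C)C)[C@@H](c3ccc(OCc5ccccc5)c(OC)c3)O4)cc(OC)c2OCc2ccccc2)ccc1OCc1ccccc1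
F10 | step 21 | ketone from F9 (bis silyl ether of 37) | COc1cc(C(=O)[C@H](CO[Si](C)(C)C(C)(C)C)c2cc([C@H]3OC[C@H]4[C@@H]3CO[C@@H]4c3cc(OC)c4c(c3)[C@@H](CO[Si](C)(C)C(C)(C)C)[C@@H](c3ccc(OCc5ccccc5)c(OC)c3)O4)cc(OC)c2OCc2ccccc2)ccc1OCc1ccccc1
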